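**Retrosynthetic overview**
1. Target 17 ⇐ seco-diene 16 by ring-closing metathesis at C1=C10 (Z); the ten-membered carbocycle is formed last.
2. 16 ⇐ α-methylene lactone 14 by Mitsunobu acetate inversion at C9, then copper hydride conjugate reduction with kinetic protonation at C11.
3. 14 ⇐ enal 6 + bromomethyl δ-lactone 12 by an indium Barbier union (C6–C7) with δ→γ lactone ring switch; the δ-lactone (first ring, temporary) comes from a small ring-closing metathesis, the γ-lactone is the second ring.
4. 6 and 12 ⇐ achiral aldehydes 1 and 7, each by chiral phosphoric acid-catalysed allylboration (sets C3 and C9, the first stereocentre of each branch).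

Assumption: carbons carry germacranolide numbers (C12 = lactone carbonyl on C11, lactone oxygen on C6, C13 = 11-methyl, C14 on C10, C15 on C4), the SMILES is read as the (3S,6S,7S,9S,11R)-1(10)Z,4E isomer, and 1 is taken as the purchasable E acetal-aldehyde.

**Route**

Step 1
Reactants: 1 (E)-4,4-dimethoxy-2-methylbut-2-enal; 2 allylboronic acid pinacol ester
Product: 4 (2E,4S)-1,1-dimethoxy-3-methylhepta-2,6-dien-4-ol, via pinacol borate ester 3 (not isolated)
Conditions: 2 (1.3 equiv), (S)-3,3'-bis(2,4,6-triisopropylphenyl)-1,1'-binaphthyl-2,2'-diyl hydrogen phosphate [(S)-TRIP] (5 mol%), 4 Å MS, toluene, −30 °C; aq NaHCO3 work-up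
Reagents that add atoms: none
Why: Chiral phosphoric acid-catalysed allylboration, in which the acid hydrogen-bonds to a pinacol oxygen and the formyl C–H in a chair six-membered transition state, so the (S)-acid sends the allyl group to one face of the enal carbonyl and sets C3 as S (the (R)-acid gives (R)-carbinols from benzaldehyde and other sp2-substituted aldehydes), while the acetal and the E alkene are inert at −30 °C.

Step 2
Reactants: 4 (2E,4S)-1,1-dimethoxy-3-methylhepta-2,6-dien-4-ol
Product: 5 (2E,4S)-1,1-dimethoxy-3-methylhepta-2,6-dien-4-yl acetate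
Conditions: Ac2O (1.5 equiv), pyridine, 4-(dimethylamino)pyridine (5 mol%), CH2Cl2, 0 °C → rt
Reagents that add atoms: acetic anhydride CC(=O)OC(C)=O
Why: Nucleophile-catalysed O-acylation of the secondary allylic alcohol, which touches no stereocentre and leaves the acetal intact in the basic medium.

Step 3
Reactants: 5 (2E,4S)-1,1-dimethoxy-3-methylhepta-2,6-dien-4-yl acetate
Product: 6 (2E,4S)-3-methyl-1-oxohepta-2,6-dien-4-yl acetate
Conditions: pyridinium p-toluenesulfonate (10 mol%), acetone/H2O 10:1, rt
Reagents that add atoms: water O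
Why: Mild acid-catalysed acetal hydrolysis (the oxocarbenium ion is allylic and forms easily) frees the C6 aldehyde in conjugation with the C4=C5 alkene, whose E geometry is the stable one, without cleaving the secondary acetate.

Step 4
Reactants: 7 methacrolein; 2 allylboronic acid pinacol ester
Product: 9 (3R)-2-methylhexa-1,5-dien-3-ol, via pinacol borate ester 8 (not isolated)
Conditions: 2 (1.2 equiv), (R)-3,3'-bis(2,4,6-triisopropylphenyl)-1,1'-binaphthyl-2,2'-diyl hydrogen phosphate [(R)-TRIP] (5 mol%), 4 Å MS, toluene, −30 °C; aq NaHCO3 work-up, product kept as a concentrated solution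
Reagents that add atoms: none
Why: The same chiral phosphoric acid-catalysed allylboration with the (R)-acid sets C9 as R on the small enal; R is the relay configuration that steers step 7 and is inverted in step 8.

Step 5
Reactants: 9 (3R)-2-methylhexa-1,5-dien-3-ol; 10 2-(bromomethyl)prop-2-enoic acid
Product: 11 (3R)-2-methylhexa-1,5-dien-3-yl 2-(bromomethyl)prop-2-enoate
Conditions: N,N'-diisopropylcarbodiimide (1.1 equiv), 4-(dimethylamino)pyridine (5 mol%), CH2Cl2, −10 → 0 °C
Reagents that add atoms: none
Why: Carbodiimide (Steglich) esterification at low temperature with only catalytic 4-(dimethylamino)pyridine, so the allylic bromide of the acid is not displaced and C9 is not involved.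

Step 6
Reactants: 11 (3R)-2-methylhexa-1,5-dien-3-yl 2-(bromomethyl)prop-2-enoate
Product: 12 (6R)-3-(bromomethyl)-6-(prop-1-en-2-yl)-5,6-dihydro-2H-pyran-2-one
Conditions: second-generation Grubbs catalyst RuCl2(H2IMes)(PCy3)(=CHPh) (3 mol%), CH2Cl2 (5 mM), 40 °C
Reagents that add atoms: none
Why: Ring-closing metathesis between the terminal vinyl group and the acrylate alkene gives the six-membered unsaturated lactone (the isopropenyl group cannot compete because it would have to form a tetrasubstituted butenolide alkene), and the ring holds C8 cis to the carbonyl, that is trans to the CH2Br carbon.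

Step 7
Reactants: 12 (6R)-3-(bromomethyl)-6-(prop-1-en-2-yl)-5,6-dihydro-2H-pyran-2-one; 6 (2E,4S)-3-methyl-1-oxohepta-2,6-dien-4-yl acetate
Product: 14 (1E,3S)-1-{(2R,3S)-3-[(2R)-2-hydroxy-3-methylbut-3-en-1-yl]-4-methylidene-5-oxooxolan-2-yl}-2-methylhexa-1,5-dien-3-yl acetate, via δ-lactone Barbier adduct 13 (not isolated)
Conditions: In powder (1.5 equiv), THF/H2O 3:1, rt; then pyridinium p-toluenesulfonate (10 mol%), toluene, 45 °C
Reagents that add atoms: none
Why: Proposed new method: a ring-locked, stereocentre-relaying 2-carbonylallyl donor – indium inserts into the C–Br bond of 12 and the allylindium adds to the aldehyde of 6 through its γ-carbon C7 in a closed six-membered chair (Zimmerman–Traxler) transition state; because the lactone ring holds C8 trans to the CH2–In carbon only the anti C6/C7 relationship can form, the C–C bond is made axially on the face of C7 opposite the pseudo-equatorial isopropenyl group at C9 (the 4,6-trans preference known for additions to 6-substituted 5,6-dihydropyran-2-ones), and the new C6 hydroxyl then attacks the δ-lactone carbonyl so that acyl transfer switches the ring to the more stable trans-disubstituted γ-lactone and frees the C9 hydroxyl, so C6 and C7 are both set from the single relay centre; closest known reaction type: indium- or zinc-mediated Barbier lactonisation of 2-(bromomethyl)acrylates and of 3-(bromomethyl)furan-2(5H)-one with aldehydes to α-methylene-γ-butyrolactones.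

Step 8
Reactants: 14 (1E,3S)-1-{(2R,3S)-3-[(2R)-2-hydroxy-3-methylbut-3-en-1-yl]-4-methylidene-5-oxooxolan-2-yl}-2-methylhexa-1,5-dien-3-yl acetate
Product: 15 (1E,3S)-1-{(2R,3S)-3-[(2S)-2-acetoxy-3-methylbut-3-en-1-yl]-4-methylidene-5-oxooxolan-2-yl}-2-methylhexa-1,5-dien-3-yl acetate
Conditions: PPh3 (1.5 equiv), diisopropyl azodicarboxylate (1.5 equiv), AcOH (2 equiv), toluene, −20 °C → rt (betaine preformed)
Reagents that add atoms: acetic acid CC(=O)O
Why: Mitsunobu reaction, in which the C9 hydroxyl is activated as the alkoxyphosphonium ion and displaced by acetate with SN2 inversion (9R to 9S), installing the second acetate with the target configuration while the preformed betaine keeps PPh3 from adding to the α-methylene lactone.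

Step 9
Reactants: 15 (1E,3S)-1-{(2R,3S)-3-[(2S)-2-acetoxy-3-methylbut-3-en-1-yl]-4-methylidene-5-oxooxolan-2-yl}-2-methylhexa-1,5-dien-3-yl acetate
Product: 16 (1E,3S)-1-{(2S,3S,4R)-3-[(2S)-2-acetoxy-3-methylbut-3-en-1-yl]-4-methyl-5-oxooxolan-2-yl}-2-methylhexa-1,5-dien-3-yl acetate
Conditions: Cu(OAc)2 (5 mol%), 1,2-bis(diphenylphosphino)benzene (5 mol%), (EtO)2MeSiH (1.5 equiv), t-BuOH (3 equiv), toluene, −20 → 0 °C
Reagents that add atoms: none
Why: Copper hydride conjugate reduction, in which hydride adds only to the unhindered exocyclic carbon C13 of the α-methylene lactone (isolated alkenes and acetates are inert) and the copper enolate is protonated by tert-butanol on the face away from the C7 side chain (kinetic protonation of a β-substituted butyrolactone enolate), leaving the C11 methyl cis to C8 (11R).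

Step 10
Reactants: 16 (1E,3S)-1-{(2S,3S,4R)-3-[(2S)-2-acetoxy-3-methylbut-3-en-1-yl]-4-methyl-5-oxooxolan-2-yl}-2-methylhexa-1,5-dien-3-yl acetate
Product: 17 (1(10)Z,4E)-(3S,6S,7S,9S,11R)-3,9-diacetoxygermacra-1(10),4-dien-12,6-olide (target)
Conditions: second-generation Hoveyda–Grubbs catalyst RuCl2(H2IMes)(=CH-C6H4-2-OiPr) (10 mol% in portions), 1,4-benzoquinone (20 mol%), toluene (1 mM), 80 °C, argon sparge
Reagents that add atoms: none
Why: Ring-closing metathesis of the terminal vinyl group onto the isopropenyl group closes the ten-membered ring, and with the E C4=C5 alkene and the trans lactone already in place the new trisubstituted alkene forms with C2 and C9 cis (Z), the less strained geometry for this cyclodeca-1,5-diene, while no stereocentre is touched under the neutral conditions.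

**Compound list**
1 | (E)-4,4-dimethoxy-2-methylbut-2-enal | COC(OC)/C=C(\C)C=O | starting material
2 | allylboronic acid pinacol ester (2-allyl-4,4,5,5-tetramethyl-1,3,2-dioxaborolane) | C=CCB1OC(C)(C)C(C)(C)O1 | starting material
3 | pinacol borate ester of 4 (O–B(pin) on C3) | COC(OC)/C=C(\C)[C@@H](OB1OC(C)(C)C(C)(C)O1)CC=C | intermediate
4 | (2E,4S)-1,1-dimethoxy-3-methylhepta-2,6-dien-4-ol | COC(OC)/C=C(\C)[C@@H](O)CC=C | intermediate
5 | (2E,4S)-1,1-dimethoxy-3-methylhepta-2,6-dien-4-yl acetate | COC(OC)/C=C(\C)[C@@H](OC(C)=O)CC=C | intermediate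
6 | (2E,4S)-3-methyl-1-oxohepta-2,6-dien-4-yl acetate | O=C/C=C(\C)[C@@H](OC(C)=O)CC=C | intermediate
7 | methacrolein (2-methylprop-2-enal) | CC(=C)C=O | starting material
8 | pinacol borate ester of 9 (O–B(pin) on C9) | CC(=C)[C@H](OB1OC(C)(C)C(C)(C)O1)CC=C | intermediate
9 | (3R)-2-methylhexa-1,5-dien-3-ol | CC(=C)[C@H](O)CC=C | intermediate
10 | 2-(bromomethyl)prop-2-enoic acid | C=C(CBr)C(=O)O | starting material
11 | (3R)-2-methylhexa-1,5-dien-3-yl 2-(bromomethyl)prop-2-enoate | CC(=C)[C@H](OC(=O)C(=C)CBr)CC=C | intermediate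
12 | (6R)-3-(bromomethyl)-6-(prop-1-en-2-yl)-5,6-dihydro-2H-pyran-2-one | CC(=C)[C@H]1CC=C(CBr)C(=O)O1 | intermediate
13 | (4S,6R)-4-[(1R,2E,4S)-4-acetoxy-1-hydroxy-3-methylhepta-2,6-dien-1-yl]-3-methylidene-6-(prop-1-en-2-yl)oxan-2-one (δ-lactone Barbier adduct; side chain at C7 trans to the isopropenyl group) | CC(=C)[C@H]1C[C@H]([C@H](O)/C=C(\C)[C@@H](OC(C)=O)CC=C)C(=C)C(=O)O1 | intermediate
14 | (1E,3S)-1-{(2R,3S)-3-[(2R)-2-hydroxy-3-methylbut-3-en-1-yl]-4-methylidene-5-oxooxolan-2-yl}-2-methylhexa-1,5-dien-3-yl acetate (trans γ-lactone, free 9R hydroxyl) | O[C@@H](C(C)=C)C[C@@H]1[C@@H](/C=C(\C)[C@@H](OC(C)=O)CC=C)OC(=O)C1=C | intermediate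
15 | (1E,3S)-1-{(2R,3S)-3-[(2S)-2-acetoxy-3-methylbut-3-en-1-yl]-4-methylidene-5-oxooxolan-2-yl}-2-methylhexa-1,5-dien-3-yl acetate | CC(=O)O[C@H](C(C)=C)C[C@@H]1[C@@H](/C=C(\C)[C@@H](OC(C)=O)CC=C)OC(=O)C1=C | intermediate
16 | (1E,3S)-1-{(2S,3S,4R)-3-[(2S)-2-acetoxy-3-methylbut-3-en-1-yl]-4-methyl-5-oxooxolan-2-yl}-2-methylhexa-1,5-dien-3-yl acetate | CC(=O)O[C@H](C(C)=C)C[C@@H]1[C@@H](/C=C(\C)[C@@H](OC(C)=O)CC=C)OC(=O)[C@@H]1C | intermediate
17 | (1(10)Z,4E)-(3S,6S,7S,9S,11R)-3,9-diacetoxygermacra-1(10),4-dien-12,6-olide | CC(=O)O[C@H]1C[C@@H]2[C@@H](/C=C(\C)[C@@H](OC(C)=O)C/C=C\1C)OC(=O)[C@@H]2C | target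

**Step count and risks**

Total steps: 10. Longest linear sequence: 7 (steps 1–3 and 7–10, or steps 4–6 and 7–10).

Most likely to fail, with fallbacks:

Step 7 (the proposed new step). The C–C bond formation itself is ordinary Barbier reactivity. The risks are the facial relay from C9 to C7, which rests on analogy with the 4,6-trans selectivity of additions to 6-substituted dihydropyranones, and a clean δ→γ ring switch without oxa-Michael addition of the freed hydroxyl. Fallback with known chemistry, setting out from 9 and 6 and coming back at 14: cross-metathesis of 9 with methyl 2-(bromomethyl)acrylate (second-generation Hoveyda–Grubbs catalyst RuCl2(H2IMes)(=CH-C6H4-2-OiPr), CH2Cl2, 40 °C) gives the open-chain allylic bromide methyl (2Z,5R)-2-(bromomethyl)-5-hydroxy-6-methylhepta-2,6-dienoate F1. The established Barbier lactonisation of such 2-(bromomethyl)enoates with aldehyde 6 (CrCl2, THF, then p-toluenesulfonic acid to close the lactone with loss of methanol) then gives 14. This gives up the ring-locked geometry and the relay, so the trans-lactone diastereomer with the right C7 configuration has to be separated by chromatography.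

Step 10. Closing a ten-membered ring onto a 1,1-disubstituted alkene that carries an allylic acetate may be slow, may give oligomers, or may give some E isomer. Fallback setting out from 14 and coming back at 17: keep the C9 hydroxyl free, because a free allylic hydroxyl accelerates ruthenium carbene formation at the neighbouring alkene whereas an allylic acetate retards it, and move the inversion to after ring closure. 14 is reduced as in step 9 (tert-butanol in excess as the external proton source) to (1E,3S)-1-{(2S,3S,4R)-3-[(2R)-2-hydroxy-3-methylbut-3-en-1-yl]-4-methyl-5-oxooxolan-2-yl}-2-methylhexa-1,5-dien-3-yl acetate F3. Ring-closing metathesis of F3 under the step 10 conditions gives the macrocyclic alcohol (1(10)Z,4E)-(3S,6S,7S,9R,11R)-3-acetoxy-9-hydroxygermacra-1(10),4-dien-12,6-olide F4. Mitsunobu reaction of F4 with acetic acid (PPh3, diisopropyl azodicarboxylate) inverts C9 and gives 17.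

Step 9. The chemoselective 1,4-reduction is reliable; the risk is a low diastereomer ratio at C11 if protonation of the copper enolate is not cleanly anti to the C7 side chain. Fallback setting out from 15 and coming back at 16: copper hydride 1,4-hydrosilylation without alcohol ([(Ph3P)CuH]6 (2 mol%), PhMe2SiH, toluene, 0 °C) gives the isolable dimethyl(phenyl)silyl ketene acetal of 16 (2-silyloxy-4,5-dihydrofuran form, C11 sp2) F2. F2 is then protonated under catalyst control with a chiral BINOL-derived N-triflyl thiophosphoramide (10 mol%) and phenol (1.1 equiv) in toluene at −78 °C, using the acid enantiomer that reinforces proton delivery anti to C8, to give 16.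

**Further compounds**
F1 | step 7 | methyl (2Z,5R)-2-(bromomethyl)-5-hydroxy-6-methylhepta-2,6-dienoate | COC(=O)/C(CBr)=C/C[C@@H](O)C(C)=C
F2 | step 9 | (1E,3S)-1-{(2R,3S)-3-[(2S)-2-acetoxy-3-methylbut-3-en-1-yl]-5-{[dimethyl(phenyl)silyl]oxy}-4-methyl-2,3-dihydrofuran-2-yl}-2-methylhexa-1,5-dien-3-yl acetate | CC(=O)O[C@H](C(C)=C)C[C@@H]1[C@@H](/C=C(\C)[C@@H](OC(C)=O)CC=C)OC(O[Si](C)(C)c2ccccc2)=C1C
F3 | step 10 | (1E,3S)-1-{(2S,3S,4R)-3-[(2R)-2-hydroxy-3-methylbut-3-en-1-yl]-4-methyl-5-oxooxolan-2-yl}-2-methylhexa-1,5-dien-3-yl acetate | O[C@@H](C(C)=C)C[C@@H]1[C@@H](/C=C(\C)[C@@H](OC(C)=O)CC=C)OC(=O)[C@@H]1C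
F4 | step 10 | (1(10)Z,4E)-(3S,6S,7S,9R,11R)-3-acetoxy-9-hydroxygermacra-1(10),4-dien-12,6-olide | O[C@@H]1C[C@@H]2[C@@H](/C=C(\C)[C@@H](OC(C)=O)C/C=C\1C)OC(=O)[C@@H]2C
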